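**Retrosynthesis**
- Caespitol (11) comes from TBS removal of 10. Ring 2 (the tetrahydropyran) is formed last by 6-endo bromoetherification, in which the tertiary C7–OH attacks the prenyl alkene through a chair-like transition state. This sets C10–Br.
- The C7 tertiary alcohol comes from Felkin–Anh methyl addition to an α-silyloxy ketone. That ketone comes from C8 α-hydroxylation of the Claisen ketone 6.
- The key C8–C9 bond and the prenyl alkene form in a [3,3] Claisen rearrangement (Saucy–Marbet type) of the enol ether derived from methyl ketone 3 and 2-methylbut-3-en-2-ol.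
- Ring 1 (the cyclohexane) is already present in (S)-limonene. Its Br/Cl pair is installed first by anti-bromochlorination, which also protects the ring alkene.

Assumption: (S)-(−)-limonene is commercially available. Diastereomer mixtures at Steps 1 and 7 are separated by silica chromatography.

---

**Step 1**
Reactants: 1 (S)-(−)-limonene
Product: 2 (1S,2S,4S)-2-bromo-1-chloro-1-methyl-4-(prop-1-en-2-yl)cyclohexane
Conditions: NBS, HCl (1 M in Et2O), CH2Cl2, −78 °C; chromatographic separation of the diastereomer
Reagents that add atoms: NBS (BrN1C(=O)CCC1=O); HCl (Cl)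
Why: Br⁺ adds to the more nucleophilic trisubstituted ring alkene and Cl⁻ opens the bromonium at tertiary C1 anti (Markovnikov bromochlorination). Both faces are attacked, so the (1S,2S) adduct with Br cis to the C4 side chain is isolated from its diastereomer. C4 is untouched.

**Step 2**
Reactants: 2
Product: 3 1-[(1S,3S,4S)-3-bromo-4-chloro-4-methylcyclohexyl]ethan-1-one
Conditions: O3, CH2Cl2/MeOH, −78 °C; then Me2S
Reagents that add atoms: ozone ([O-][O+]=O), which supplies the carbonyl O
Why: Ozonolysis cleaves the only remaining alkene, the isopropenyl group, to the methyl ketone. The mild, non-enolizing conditions leave C4 and the ring halides unchanged.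

**Step 3**
Reactants: 3
Product: 4 (1S,2S,4S)-2-bromo-1-chloro-4-(1,1-dimethoxyethyl)-1-methylcyclohexane
Conditions: HC(OMe)3, TsOH (cat.), MeOH, rt
Reagents that add atoms: trimethyl orthoformate (COC(OC)OC); methanol (CO)
Why: Acid-catalysed ketalization with orthoformate as water scavenger prepares the ketal for the Claisen exchange. Nothing is changed at any stereocenter.

**Step 4 (key step)**
Reactants: 4; 5 2-methylbut-3-en-2-ol (CC(C)(O)C=C)
Product: 6 1-[(1S,3S,4S)-3-bromo-4-chloro-4-methylcyclohexyl]-5-methylhex-4-en-1-one
Conditions: 5 (8 equiv), PPTS (0.1 equiv), PhMe, 120 °C, slow distillation of MeOH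
Reagents that add atoms: none beyond the listed reactants
Why: Ketal exchange with the tertiary allylic alcohol, loss of MeOH to the terminal enol ether ring–C(=CH2)–O–CMe2CH=CH2, and [3,3] Claisen rearrangement form the C8–C9 bond and the trisubstituted prenyl alkene. The reverse-prenyl ether guarantees bond formation at the CH2 terminus, and the ring stereocenters are untouched.

**Step 5**
Reactants: 6
Product: 7 (2R)-1-[(1S,3S,4S)-3-bromo-4-chloro-4-methylcyclohexyl]-2-hydroxy-5-methylhex-4-en-1-one
Conditions: LDA, THF, −78 °C; then O2, P(OEt)3, −78 °C to rt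
Reagents that add atoms: O2 (O=O)
Why: Kinetic deprotonation at the less hindered C8 CH2 (not C4–H) gives the enolate, and oxygenation followed by phosphite reduction of the hydroperoxide gives the α-hydroxy ketone. The new C8 center is set, moderately, by the allylic C4 stereocenter, and the C8 epimers are carried on.

**Step 6**
Reactants: 7
Product: 8 (2R)-2-(tert-butyldimethylsilyloxy) analogue of 7
Conditions: TBSCl, imidazole, DMF, 40 °C
Reagents that add atoms: TBSCl (CC(C)(C)[Si](C)(C)Cl)
Why: Silylation stops chelation in the next step, so Felkin–Anh control operates, and it also blocks formation of a tetrahydrofuran later.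

**Step 7**
Reactants: 8
Product: 9 (2R,3R)-2-[(1S,3S,4S)-3-bromo-4-chloro-4-methylcyclohexyl]-3-(tert-butyldimethylsilyloxy)-6-methylhept-5-en-2-ol
Conditions: MeLi, CeCl3, THF, −78 °C; chromatographic separation of the C4/C7/C8 diastereomers
Reagents that add atoms: MeLi (C[Li])
Why: Organocerium methyl addition avoids enolization of the hindered ketone. With the bulky non-chelating OTBS group, Felkin–Anh addition sets C7 relative to C8 as in the target, and the diastereomer with the correct C4 relationship is isolated.

**Step 8**
Reactants: 9
Product: 10 TBS ether of caespitol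
Conditions: NBS, 2,6-di-tert-butylpyridine, CH2Cl2, −20 °C
Reagents that add atoms: NBS (BrN1C(=O)CCC1=O)
Why: Br⁺ adds to the prenyl alkene and the tertiary C7–OH closes onto the tertiary carbon C11 in a 6-endo, chair-like, anti-periplanar bromoetherification. This places C10–Br equatorial and gives the target's relative configuration. The TBS-protected C8–OH cannot compete as a nucleophile.

**Step 9**
Reactants: 10
Product: 11 caespitol
Conditions: TBAF, THF, 0 °C to 50 °C
Reagents that add atoms: none
Why: Fluoride cleaves the silyl ether. The ether, both halide types and all stereocenters survive.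

---

**Compound list**

| No. | Name | SMILES | Role |
|---|---|---|---|
| 1 | (S)-(−)-limonene | C=C(C)[C@H]1CCC(C)=CC1 | starting material |
| 2 | (1S,2S,4S)-2-bromo-1-chloro-1-methyl-4-isopropenylcyclohexane | C=C(C)[C@H]1CC[C@](C)(Cl)[C@@H](Br)C1 | intermediate |
| 3 | methyl ketone from ozonolysis of 2 | CC(=O)[C@H]1CC[C@](C)(Cl)[C@@H](Br)C1 | intermediate |
| 4 | dimethyl ketal of 3 | COC(C)(OC)[C@H]1CC[C@](C)(Cl)[C@@H](Br)C1 | intermediate |
| 5 | 2-methylbut-3-en-2-ol | CC(C)(O)C=C | starting material |
| 6 | Claisen ketone | CC(C)=CCCC(=O)[C@H]1CC[C@](C)(Cl)[C@@H](Br)C1 | intermediate |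
| 7 | α-hydroxy ketone | CC(C)=CC[C@@H](O)C(=O)[C@H]1CC[C@](C)(Cl)[C@@H](Br)C1 | intermediate |
| 8 | α-TBS-oxy ketone | CC(C)=CC[C@@H](O[Si](C)(C)C(C)(C)C)C(=O)[C@H]1CC[C@](C)(Cl)[C@@H](Br)C1 | intermediate |
| 9 | tertiary alcohol, TBS ether | CC(C)=CC[C@@H](O[Si](C)(C)C(C)(C)C)[C@](C)(O)[C@H]1CC[C@](C)(Cl)[C@@H](Br)C1 | intermediate |
| 10 | TBS-caespitol | CC1(C)O[C@](C)([C@H]2CC[C@](C)(Cl)[C@@H](Br)C2)[C@H](O[Si](C)(C)C(C)(C)C)C[C@H]1Br | intermediate |
| 11 | caespitol, (2R,3R,5R)-5-bromo-2-[(1S,3S,4S)-3-bromo-4-chloro-4-methylcyclohexyl]-2,6,6-trimethyloxan-3-ol | CC1(C)O[C@](C)([C@H]2CC[C@](C)(Cl)[C@@H](Br)C2)[C@H](O)C[C@H]1Br | target |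

**Total steps:** 9. **Longest linear sequence:** 9 steps from 1.

**Three steps most likely to fail**
1. **Step 1.** The Br-cis-to-side-chain isomer needs a twist-boat opening, so it is likely the minor product of the anti-bromochlorination.
   - Fallback: syn-dihydroxylate 1 (OsO4), open the cyclic orthoacetate at C2 with bromide (inversion), then convert the tertiary acetate to Cl with retention via bromonium assistance (TiCl4). Then resume at Step 2.
2. **Step 4.** The mixed-ketal Claisen may give the wrong enol ether (C4 side), epimerize C4, or ionize the tertiary chloride.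
   - Fallback: drop the acid/heat route and alkylate the kinetic lithium enolate of 3 with prenyl bromide at −78 °C to reach 6 directly.
3. **Step 8.** Bromoetherification has to build a 2,2,6,6-tetrasubstituted tetrahydropyran from a hindered tertiary alcohol, and 5-exo closure or wrong C10 configuration could compete.
   - Fallback: epoxidize the prenyl alkene, close by acid-catalysed 6-endo opening of the epoxide by C7–OH at C11 to give the C10-hydroxy tetrahydropyran, then convert C10–OH to Br by Appel substitution with inversion.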